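Millimolar per second is the unit I reckon in: the solid substrate in this flask meets the coupling partner through solution, as a feed of dissolved substrate.

    coupling partner + protic impurity → quenched reagent (k1 = 49 /M/s)
    dissolved substrate + coupling partner → target (k2 = 6.5 /M/s)
    solid substrate + target → side product B (k3 = 1.5 /M/s)
    solid product ⇌ target, rate k4*(cs4 - [target]) while solid is left; crystals form when [target] > cs4 (cs4 = 3.7 mM, k4 = 4.2 /s)
    solid substrate ⇌ dissolved substrate, rate k5*(cs5 - [dissolved substrate]) while solid is left; crystals form when [dissolved substrate] > cs5 (cs5 = 3.8 mM, k5 = 0.032 /s)
    2 dissolved substrate → side product A (k6 = 12 /M/s)

solid substrate 11 mM; coupling partner 27.5 mM; protic impurity 0.550 mM; time 1.0 min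

- south-west: doubling the solubility in step 5, all else as stated
- north: doubling the dissolution coefficient of step 4, all else as stated
- south-east: doubling the solubility in step 4, all else as stated
- east: doubling the dissolution coefficient of step 5, all else as stated

- a species is counted by the solid substrate in it: one side product A or side product B counts as two
- amounts and yields of target count solid product too
- for a step with 2 of a species take k times the square, and two of it per event
- given per volume of solution although it is solid: solid substrate, solid product
- at the start none of the solid substrate is in solution
- dissolved substrate means what is dissolved; the solid is not counted in it
- run time (flask): 1.0 min

1. how much target and solid product together there is at 1.0 min, in percent of the solid substrate charged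
2. concentration of dissolved substrate in solution at 15 s, in percent of saturation
3. the change that raises the amount of target and solid product together at 1.0 min, in percent of the solid substrate charged most ("none" if none brings more than 2 percentage points) (south-west / north / south-east / east / none)
4. amount of target and solid product together at 1.0 min, in percent of the solid substrate charged, after south-east

Solid dissolves at 0.032 /s times the gap below the solubility 3.8 mM, and 27.5 mM of coupling partner with 6.5 /M/s removes dissolved substrate at a pseudo-first-order constant of 0.179 /s. This gives 15.2% as the hold-up fraction f, the dissolving coefficient divided by itself plus the removal constant: the share of saturation at which feed equals use by coupling, with the coupling partner as charged. The approach to it has the time constant 4.74 s, and 15 s is 3.16 such times, so I expect sat near 14.6%.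

The feed is then 0.103 mM/s, which over 1.0 min is 56.3% of the charge. The steps to side product A and side product B also draw on this material, so I commit y to less than that, though I don't reckon how much. South-west makes the feed 0.206 mM/s and east 0.179 mM/s, so south-west gives more, and I choose it. South-east acts on the step between target and solid product, which are counted together, so I expect yb close to y.

The forecast gives y 38.5%, sat 14.5%, best south-west and yb 38.2%, on the ground that “Dissolution of the solid is the bottleneck”.

The simulation gives y 37.0%, sat 14.3%, best south-west (gain 34 percentage points, east 30 points) and yb 36.9%.

At 0.490 min dissolved substrate in this flask is made 1.02 times as fast as it is used, and its half-life by coupling, 0.072 min, is shorter than the run. Reckoned with the coupling partner as charged, f puts dissolved substrate at 5.25% of the charge, and this flask holds 5.30% at 0.500 min.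

In the neighbour flask with 69 mM of coupling partner, f falls to 6.66%, which means 2.30% of the charge dissolved. That neighbour flask shows 2.49% at 1.00 min, with y at 47.2%.

(The rate constants are assumed.)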